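**Retrosynthetic overview**
1. Target ⇒ site-selective acylation of methyl (−)-shikimate: 5-O-(2R)-2-methylbutanoate first (3,4-acetonide in place), then 4-O-propanoate (3-O-TBS in place), then 3-O-acetate.
2. (2R)-2-Methylbutanoic acid ⇒ Evans methylation of N-butanoyl-(R)-4-benzyloxazolidinone.
3. Methyl shikimate ⇒ ring-closing metathesis of an acyclic triol diene; this forms the only ring (the cyclohexene).
4. Triol diene ⇒ key C5–C6 bond by indium-mediated carbonyl allylation of (2R,3R)-2,3-dihydroxypent-4-enal with methyl 2-(bromomethyl)acrylate; chelation control sets C5.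
5. Enal ⇒ D-ribose via zinc fragmentation of methyl 5-deoxy-5-iodoribofuranoside; ribose C3 and C2 become shikimate C3 and C4.

Assumption: the SMILES is read as methyl 3-O-acetyl-4-O-propanoyl-5-O-[(2R)-2-methylbutanoyl]shikimate, ring (3R,4S,5R) as in natural (−)-shikimate, side chain (2R); selectivities quoted are expectations, not measured values.

**Route**

Step 1
Reactants: 1 (R)-4-benzyl-1,3-oxazolidin-2-one; 2 butanoyl chloride
Product: 4 (R)-4-benzyl-3-butanoyl-1,3-oxazolidin-2-one, via N-lithio oxazolidinone 3 (not isolated)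
Conditions: n-BuLi, THF, −78 °C; then 2, −78 to 0 °C
Reagents that add atoms: none
Why: N-acylation of the lithiated oxazolidinone by the acid chloride (Evans auxiliary loading) is fast and clean and creates no new stereocentre.

Step 2
Reactants: 4 (R)-4-benzyl-3-butanoyl-1,3-oxazolidin-2-one
Product: 6 (R)-4-benzyl-3-[(2R)-2-methylbutanoyl]-1,3-oxazolidin-2-one, via sodium Z-enolate 5 (not isolated)
Conditions: NaN(SiMe3)2, THF, −78 °C; then MeI, −78 °C; chromatography and recrystallisation to one diastereomer
Reagents that add atoms: iodomethane, CI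
Why: Evans asymmetric alkylation, in which the chelated Z-enolate is methylated on the face opposite the benzyl group of the (R)-auxiliary, sets the new α-stereocentre as R (about 10:1 before purification).

Step 3
Reactants: 6 (R)-4-benzyl-3-[(2R)-2-methylbutanoyl]-1,3-oxazolidin-2-one
Product: 8 (2R)-2-methylbutanoic acid, via lithium peroxycarboxylate 7 (not isolated)
Conditions: LiOH, 30% H2O2, THF/H2O 3:1, 0 °C; then Na2SO3 (aq); extract auxiliary; then HCl to pH 2
Reagents that add atoms: hydrogen peroxide, OO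
Why: Hydroperoxide-mediated exocyclic imide cleavage (Evans LiOOH hydrolysis) releases the acid without epimerising the non-activated α-stereocentre and returns the auxiliary.

Step 4
Reactants: 9 D-ribose
Product: 10 methyl β-D-ribofuranoside
Conditions: MeOH, H2SO4 (cat.), 0–4 °C, 20 h; then NaHCO3
Reagents that add atoms: methanol, CO
Why: Kinetic Fischer glycosidation at low temperature gives the furanosides (β major; the minor α-anomer is carried along because C1 later becomes the aldehyde carbon) and leaves C2–C4 of ribose untouched.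

Step 5
Reactants: 10 methyl β-D-ribofuranoside
Product: 11 methyl 5-deoxy-5-iodo-β-D-ribofuranoside
Conditions: PPh3, I2, imidazole, THF, 60 °C
Reagents that add atoms: iodine, II
Why: Garegg–Samuelsson (Appel-type) iodination is selective for the only primary hydroxyl and does not touch the secondary cis-diol or any stereocentre.

Step 6
Reactants: 11 methyl 5-deoxy-5-iodo-β-D-ribofuranoside; 12 methyl 2-(bromomethyl)acrylate
Product: 15 methyl (4R,5S,6R)-4,5,6-trihydroxy-2-methylideneoct-7-enoate, via dihydroxypentenal 13 (not isolated), via allylindium reagent 14 (not isolated)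
Conditions: Zn dust, THF/H2O 4:1, sonication, 40 °C; filter off Zn; then In powder, 12, rt; neutral work-up
Reagents that add atoms: none
Why: Bernet–Vasella zinc fragmentation unmasks the α,β-dihydroxy enal, and the indium-mediated Barbier carbonyl allylation in water then proceeds through a Cram chelate between indium, the aldehyde oxygen and the free α-hydroxyl, so the new carbinol carbon C4 (shikimate C5) is formed syn (threo) to C5 with R configuration (about 4–6:1 expected, the minor epimer being removed by crystallisation of 16 or chromatography of 17).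

Step 7
Reactants: 15 methyl (4R,5S,6R)-4,5,6-trihydroxy-2-methylideneoct-7-enoate
Product: 16 methyl shikimate
Conditions: second-generation Grubbs catalyst RuCl2(=CHPh)(H2IMes)(PCy3) (5 mol %), CH2Cl2 (0.01 M), 40 °C
Reagents that add atoms: none
Why: Ring-closing olefin metathesis joins the vinyl group and the 1,1-disubstituted acrylate alkene with loss of ethylene to give the conjugated trisubstituted cyclohexene, leaving the three carbinol centres untouched.

Step 8
Reactants: 16 methyl shikimate
Product: 17 methyl 3,4-O-isopropylidene shikimate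
Conditions: 2,2-dimethoxypropane, TsOH·H2O (cat.), acetone, rt
Reagents that add atoms: 2,2-dimethoxypropane, COC(C)(C)OC
Why: Acid-catalysed transacetalisation forms the five-membered acetal only across the cis-3,4-diol, leaving the trans-disposed 5-hydroxyl free and no stereocentre affected.

Step 9
Reactants: 17 methyl 3,4-O-isopropylidene shikimate; 8 (2R)-2-methylbutanoic acid
Product: 18 methyl 3,4-O-isopropylidene-5-O-[(2R)-2-methylbutanoyl]shikimate
Conditions: EDC·HCl, DMAP, CH2Cl2, 0 °C to rt
Reagents that add atoms: none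
Why: Steglich esterification acylates the only free hydroxyl with retention at C5, and the simple α-alkyl stereocentre of the acid is not epimerised under these mild conditions.

Step 10
Reactants: 18 methyl 3,4-O-isopropylidene-5-O-[(2R)-2-methylbutanoyl]shikimate
Product: 19 methyl 5-O-[(2R)-2-methylbutanoyl]shikimate
Conditions: AcOH/H2O 4:1, 50 °C
Reagents that add atoms: none
Why: Mild aqueous-acid acetal hydrolysis removes the isopropylidene group while both esters survive and acid-catalysed migration of the hindered branched acyl group from O5 is negligible.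

Step 11
Reactants: 19 methyl 5-O-[(2R)-2-methylbutanoyl]shikimate
Product: 20 methyl 3-O-(tert-butyldimethylsilyl)-5-O-[(2R)-2-methylbutanoyl]shikimate
Conditions: TBSCl (1.1 equiv), imidazole, DMF, −20 to 0 °C
Reagents that add atoms: tert-butyldimethylsilyl chloride, CC(C)(C)[Si](C)(C)Cl
Why: Sterically controlled monosilylation occurs at the allylic 3-hydroxyl, which has one oxygenated sp3 neighbour, rather than at the 4-hydroxyl flanked by C3–O and the bulky C5 ester.

Step 12
Reactants: 20 methyl 3-O-(tert-butyldimethylsilyl)-5-O-[(2R)-2-methylbutanoyl]shikimate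
Product: 21 methyl 3-O-(tert-butyldimethylsilyl)-5-O-[(2R)-2-methylbutanoyl]-4-O-propanoylshikimate
Conditions: (EtCO)2O, pyridine, DMAP (cat.), CH2Cl2, 0 °C to rt
Reagents that add atoms: propanoic anhydride, CCC(=O)OC(=O)CC
Why: DMAP-catalysed acylation of the single remaining hydroxyl gives the propanoate with retention, the silyl ether and the other esters being inert.

Step 13
Reactants: 21 methyl 3-O-(tert-butyldimethylsilyl)-5-O-[(2R)-2-methylbutanoyl]-4-O-propanoylshikimate
Product: 22 methyl 5-O-[(2R)-2-methylbutanoyl]-4-O-propanoylshikimate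
Conditions: HF·pyridine, pyridine, THF, 0 °C to rt
Reagents that add atoms: none
Why: Fluoride-mediated desilylation under buffered acidic conditions cleaves the silyl ether without the base-promoted O4-to-O3 acyl migration that basic fluoride sources could cause.

Step 14
Reactants: 22 methyl 5-O-[(2R)-2-methylbutanoyl]-4-O-propanoylshikimate
Product: 23 methyl (3R,4S,5R)-3-acetoxy-5-[(2R)-2-methylbutanoyloxy]-4-propanoyloxycyclohex-1-ene-1-carboxylate
Conditions: Ac2O, pyridine, DMAP (cat.), CH2Cl2, 0 °C
Reagents that add atoms: acetic anhydride, CC(=O)OC(C)=O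
Why: Fast DMAP-catalysed acetylation of the liberated allylic alcohol at 0 °C outruns acyl migration and completes the triester with all four stereocentres unchanged.

**Compound list**
1 | (R)-4-benzyl-1,3-oxazolidin-2-one | O=C1N[C@H](Cc2ccccc2)CO1 | starting material
2 | butanoyl chloride | CCCC(Cl)=O | starting material
3 | N-lithio-(R)-4-benzyl-1,3-oxazolidin-2-one | [Li]N1[C@H](Cc2ccccc2)COC1=O | intermediate (not isolated)
4 | (R)-4-benzyl-3-butanoyl-1,3-oxazolidin-2-one | CCCC(=O)N1[C@H](Cc2ccccc2)COC1=O | intermediate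
5 | sodium (Z)-enolate of 4 | CC/C=C(\O[Na])N1[C@H](Cc2ccccc2)COC1=O | intermediate (not isolated)
6 | (R)-4-benzyl-3-[(2R)-2-methylbutanoyl]-1,3-oxazolidin-2-one | CC[C@@H](C)C(=O)N1[C@H](Cc2ccccc2)COC1=O | intermediate
7 | lithium (2R)-2-methylbutaneperoxoate | [Li+].CC[C@@H](C)C(=O)O[O-] | intermediate (not isolated)
8 | (2R)-2-methylbutanoic acid | CC[C@@H](C)C(O)=O | intermediate
9 | D-ribose (aldehydo form drawn) | O=C[C@H](O)[C@H](O)[C@H](O)CO | starting material
10 | methyl β-D-ribofuranoside (β-anomer drawn; minor α-anomer carried along) | CO[C@H]1[C@H](O)[C@H](O)[C@@H](CO)O1 | intermediate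
11 | methyl 5-deoxy-5-iodo-β-D-ribofuranoside | CO[C@H]1[C@H](O)[C@H](O)[C@@H](CI)O1 | intermediate
12 | methyl 2-(bromomethyl)acrylate | COC(=O)C(=C)CBr | starting material
13 | (2R,3R)-2,3-dihydroxypent-4-enal | O=C[C@H](O)[C@H](O)C=C | intermediate (not isolated)
14 | 2-(methoxycarbonyl)allylindium (drawn as the monovalent allylindium species) | COC(=O)C(=C)C[In] | intermediate (not isolated)
15 | methyl (4R,5S,6R)-4,5,6-trihydroxy-2-methylideneoct-7-enoate | COC(=O)C(=C)C[C@@H](O)[C@H](O)[C@H](O)C=C | intermediate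
16 | methyl shikimate, methyl (3R,4S,5R)-3,4,5-trihydroxycyclohex-1-ene-1-carboxylate | O[C@@H]1[C@H](O)C=C(C(=O)OC)C[C@H]1O | intermediate
17 | methyl 3,4-O-isopropylidene shikimate, methyl (3aR,7R,7aS)-7-hydroxy-2,2-dimethyl-3a,6,7,7a-tetrahydro-1,3-benzodioxole-5-carboxylate | CC1(C)O[C@@H]2[C@H](O1)C=C(C(=O)OC)C[C@H]2O | intermediate
18 | methyl 3,4-O-isopropylidene-5-O-[(2R)-2-methylbutanoyl]shikimate | CC1(C)O[C@@H]2[C@H](O1)C=C(C(=O)OC)C[C@H]2OC(=O)[C@H](C)CC | intermediate
19 | methyl 5-O-[(2R)-2-methylbutanoyl]shikimate | O[C@@H]1[C@H](O)C=C(C(=O)OC)C[C@H]1OC(=O)[C@H](C)CC | intermediate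
20 | methyl 3-O-(tert-butyldimethylsilyl)-5-O-[(2R)-2-methylbutanoyl]shikimate | O[C@@H]1[C@H](O[Si](C)(C)C(C)(C)C)C=C(C(=O)OC)C[C@H]1OC(=O)[C@H](C)CC | intermediate
21 | methyl 3-O-(tert-butyldimethylsilyl)-5-O-[(2R)-2-methylbutanoyl]-4-O-propanoylshikimate | CCC(=O)O[C@@H]1[C@H](O[Si](C)(C)C(C)(C)C)C=C(C(=O)OC)C[C@H]1OC(=O)[C@H](C)CC | intermediate
22 | methyl 5-O-[(2R)-2-methylbutanoyl]-4-O-propanoylshikimate | CCC(=O)O[C@@H]1[C@H](O)C=C(C(=O)OC)C[C@H]1OC(=O)[C@H](C)CC | intermediate
23 | methyl (3R,4S,5R)-3-acetoxy-5-[(2R)-2-methylbutanoyloxy]-4-propanoyloxycyclohex-1-ene-1-carboxylate | CCC(=O)O[C@@H]1[C@H](OC(C)=O)C=C(C(=O)OC)C[C@H]1OC(=O)[C@H](C)CC | target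

**Step count and risks**

Total steps: 14. Longest linear sequence: 11 steps (steps 4–14, from D-ribose 9 to 23); the acid 8 is made in 3 steps and joins at step 9.

Steps most likely to fail:

Step 6 (diastereoselectivity and handling of the unprotected tandem fragmentation–allylation). If chelation control is too weak, the C5 centre is instead set by Felkin–Anh addition to an acetonide-protected aldehyde and then inverted. This fallback sets out from 9 and comes back at 17.
- Acetone/MeOH/HCl converts 9 into methyl 2,3-O-isopropylidene-β-D-ribofuranoside F1.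
- PPh3/I2/imidazole gives methyl 5-deoxy-5-iodo-2,3-O-isopropylidene-β-D-ribofuranoside F2.
- Zn in THF/aqueous NH4Cl fragments it to (4R,5R)-2,2-dimethyl-5-vinyl-1,3-dioxolane-4-carbaldehyde F3.
- F3 is allylated in the same flask with 12 and Zn to the 4,5-anti alcohol methyl (4S)-4-[(4S,5R)-2,2-dimethyl-5-vinyl-1,3-dioxolan-4-yl]-4-hydroxy-2-methylidenebutanoate F4. Any syn isomer formed leads to 17 directly after metathesis.
- Mitsunobu inversion (PPh3, DIAD, 4-nitrobenzoic acid, toluene) gives methyl (4R)-4-[(4S,5R)-2,2-dimethyl-5-vinyl-1,3-dioxolan-4-yl]-2-methylidene-4-(4-nitrobenzoyloxy)butanoate F5.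
- Ring-closing metathesis with the second-generation Grubbs catalyst gives methyl 3,4-O-isopropylidene-5-O-(4-nitrobenzoyl)shikimate F6.
- K2CO3/MeOH removes the nitrobenzoate and gives 17.

Step 7 (metathesis onto an electron-poor 1,1-disubstituted alkene in a free triol, with possible solubility, chelation or isomerisation problems). The fallback runs the metathesis on a fully protected substrate. It sets out from 15 and comes back at 16.
- Ac2O/pyridine/DMAP gives methyl (4R,5S,6R)-4,5,6-triacetoxy-2-methylideneoct-7-enoate F7.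
- The second-generation Hoveyda–Grubbs catalyst RuCl2(=CH-C6H4-2-OiPr)(H2IMes) in toluene at 80 °C closes the ring to methyl 3,4,5-tri-O-acetylshikimate F8.
- K2CO3 (cat.)/MeOH at 0 °C removes the acetates and gives 16.

Step 11 (regioselective monosilylation of the 3,4-diol). The fallback differentiates the two hydroxyls by orthoester opening instead of sterically controlled silylation. It sets out from 19 and comes back at 23, bypassing 20–22.
- Trimethyl orthoacetate with catalytic camphorsulfonic acid in CH2Cl2 gives methyl 3,4-O-(1-methoxyethylidene)-5-O-[(2R)-2-methylbutanoyl]shikimate F9.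
- Brief treatment with 80% aqueous AcOH opens the orthoester to the pseudoaxial ester, methyl 3-O-acetyl-5-O-[(2R)-2-methylbutanoyl]shikimate F10.
- Immediate propanoylation ((EtCO)2O, pyridine, DMAP, 0 °C) gives 23.

Further compounds
F1 | step 6 | methyl 2,3-O-isopropylidene-β-D-ribofuranoside | CO[C@H]1[C@@H]2OC(C)(C)O[C@@H]2[C@@H](CO)O1
F2 | step 6 | methyl 5-deoxy-5-iodo-2,3-O-isopropylidene-β-D-ribofuranoside | CO[C@H]1[C@@H]2OC(C)(C)O[C@@H]2[C@@H](CI)O1
F3 | step 6 | (4R,5R)-2,2-dimethyl-5-vinyl-1,3-dioxolane-4-carbaldehyde | O=C[C@@H]1OC(C)(C)O[C@@H]1C=C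
F4 | step 6 | methyl (4S)-4-[(4S,5R)-2,2-dimethyl-5-vinyl-1,3-dioxolan-4-yl]-4-hydroxy-2-methylidenebutanoate | COC(=O)C(=C)C[C@H](O)[C@@H]1OC(C)(C)O[C@@H]1C=C
F5 | step 6 | methyl (4R)-4-[(4S,5R)-2,2-dimethyl-5-vinyl-1,3-dioxolan-4-yl]-2-methylidene-4-(4-nitrobenzoyloxy)butanoate | COC(=O)C(=C)C[C@@H](OC(=O)c1ccc(cc1)[N+](=O)[O-])[C@@H]2OC(C)(C)O[C@@H]2C=C
F6 | step 6 | methyl 3,4-O-isopropylidene-5-O-(4-nitrobenzoyl)shikimate | CC1(C)O[C@@H]2[C@H](O1)C=C(C(=O)OC)C[C@H]2OC(=O)c1ccc(cc1)[N+](=O)[O-]
F7 | step 7 | methyl (4R,5S,6R)-4,5,6-triacetoxy-2-methylideneoct-7-enoate | COC(=O)C(=C)C[C@@H](OC(C)=O)[C@H](OC(C)=O)[C@H](OC(C)=O)C=C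
F8 | step 7 | methyl 3,4,5-tri-O-acetylshikimate | CC(=O)O[C@@H]1[C@H](OC(C)=O)C=C(C(=O)OC)C[C@H]1OC(C)=O
F9 | step 11 | methyl 3,4-O-(1-methoxyethylidene)-5-O-[(2R)-2-methylbutanoyl]shikimate (both epimers at the orthoester carbon) | COC1(C)O[C@@H]2[C@H](O1)C=C(C(=O)OC)C[C@H]2OC(=O)[C@H](C)CC
F10 | step 11 | methyl 3-O-acetyl-5-O-[(2R)-2-methylbutanoyl]shikimate | O[C@@H]1[C@H](OC(C)=O)C=C(C(=O)OC)C[C@H]1OC(=O)[C@H](C)CC
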